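## Structural features

The target, 5-hydroxy-7,8-dimethoxy-2-(2,3,4,5-tetramethoxyphenyl)-4H-chromen-4-one (C21H22O9), is a flavone: benzene ring A is fused to 4-pyranone ring C, which carries benzene ring B at C2 through the single C2–C1' bond. Ring A has a free phenol at C5 (hydrogen-bonded to the C4 carbonyl), methyl ethers at C7 and C8, and hydrogen only at C6. Ring B has four adjacent methoxy groups at C2' to C5' and hydrogen only at C6'. The target has no stereocentre, so no stereocentres stand next to each other; the only one met on the way, C2 of a flavanone, is racemic and is erased on dehydrogenation. The fragile points are the pyranone ring (opened by hot alkali), the possible acid-induced scrambling of a 5,7,8- to a 5,6,7-oxygenated ring A through ring opening and reclosure, the air-sensitive hydroquinone at the 5,8-dihydroxy stage, and the six aryl methyl ethers towards Lewis acids. The real difficulty is regiochemical: only one of seven peripheral oxygens may stay free, at C5, and the C8 oxygen must be placed on a ring whose C6 and C8 are electronically similar. The key step uses the fact that the oxygens at C5, C7 and C8a are mutually meta and that C4a carries the acyl carbon C4, so ring A is an acylphloroglucinol. It can therefore be folded from a linear tricarbonyl chain masked as a 4-methoxy-2-pyrone by forming the C4a–C5 bond; the pyrone methoxy group becomes the 7-methoxy group, and the symmetry of the resulting 2,6-dihydroxy-4-methoxyphenyl ketone makes closure of ring C unambiguous.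

## Logic of the disconnections

16 to 15: the O–CH3 bond at C8 is cut. The 5-hydroxyl is chelated to the C4 carbonyl and the 8-hydroxyl is not, so the two phenols of 15 are already differentiated and no protecting group is needed. The forward step must methylate once only and must keep air away from the hydroquinone.

15 to 13 (through 14): the C8–O bond is cut. C8 is the only position para to the 5-phenoxide oxygen, so a para-selective phenol oxidation can add the last oxygen to a finished flavone. The gain is that ring A can be made with a symmetrical 5,7-dioxygenation pattern. The demand is that the alkaline oxidant leaves ring C and the electron-rich ring B alone.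

13 to 11 (through 12): the O1–C2 bond is cut and the C2=C3 unsaturation is removed, which gives a 2'-hydroxychalcone. Either of the two equivalent ortho hydroxyls of 11 can add to the enone, so only one flavanone is possible. The forward step must combine oxa-Michael closure and dehydrogenation without halogenating ring A.

11 to 9 (through 10): the C4a–C5 bond is cut, which unfolds ring A into a tricarbonyl chain that is stored as a 4-methoxy-2-pyrone with the cinnamoyl unit already attached. This removes an aromatic ring and its three differentiated oxygens in one operation. The forward step must fold in the Claisen mode only and must tolerate the enone.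

9 to 5 and 6 (through 7 and 8): the bond between the pyrone-bound methylene (future C4a) and the ketone carbon (future C4) is cut. This separates a purchased pyrone from an acyl donor that carries all of ring B. The forward step needs deprotonation at the 6-methyl group and not on the ring, and 1,2- rather than 1,4-addition to the unsaturated acyl donor with no over-addition.

5 to 3 and 4: the alkene (future C2–C3) is cut by an olefination, which delivers the E double bond and the acylating function together. The demand is only E selectivity, which a stabilised phosphonate anion provides.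

3 to 1 (through 2): the aryl–formyl bond (future C1'–C2) is cut. The two free positions of 1 are equivalent by symmetry, so electrophilic formylation can give only one aldehyde.

## Other disconnections considered

Alternative 1: The cut is the C1'–C2' bond of ring B, which would be built from dimethyl squarate A3 and a two-carbon vinyl unit on C2 of a finished 5,7,8-trimethoxychromone.
- Forward step: 1,2-addition of the vinyl-metal reagent to A3 would give the 4-hydroxy-4-alkenylcyclobutenone A2. Heating A2 in an inert aromatic solvent would open the four-membered ring to a dienylketene (Moore rearrangement), and 6π electrocyclisation followed by tautomerisation would give the hydroquinone A1.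
- In its favour: the thermal step is neutral, the ring B oxygen pattern is fixed by the squarate, and the 8-oxygen of ring A would be carried from the start. No late persulfate oxidation would be needed, and on this point it is better than the chosen plan.
- Against it: ring B is the one part of the target that can be bought intact as 1. The vinyl-metal reagent would carry an electrophilic chromone, so its generation is doubtful. The 5,7,8-trioxygenated ring A would still have to be made separately. A1 is an oxidation-prone hydroquinone that needs two O-methylations and then selective cleavage of the 5-methyl ether.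
- Comparison: on structure, it builds the easy ring and leaves the hard one unsolved, whereas the chosen plan builds ring A with its oxygens differentiated. On mechanism, both are regiocontrolled ring-forming folds and are equal in that respect. On step economy, the alternative is clearly longer.

Alternative 2: The cut is through ring C at C8a–O1, C4a–C4 and O1–C2, which would join the arylpropiolic acid A5 to the aryne released from the silyl triflate A6.
- Forward step: a fluoride source would generate the aryne. The carboxylate of A5 would add at the aryne carbon remote from the flanking methoxy group, the resulting aryl anion would take the acyl group (net insertion into the carboxyl C–O bond), and the ortho-acylphenoxide would close onto the ynone in a 6-endo-dig oxa-Michael addition to give A4.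
- In its favour: it is convergent, the regiochemistry of addition to a 3-methoxy-substituted aryne is predictable and places the acyl group next to the methoxy group as required, and the flavone oxidation level is reached without a dehydrogenation. On these three points it is the equal or the better of the chosen plan. A5 should be about two steps from 3.
- Against it: A4 has a 5-methyl ether and no 8-oxygen, so C8 halogenation, methoxylation and selective 5-O-demethylation would follow. A6 needs about three steps of its own. Aryl ester formation without acyl shift, capture of a second aryne, 5-exo-dig closure to an aurone and decarboxylation of A5 could all compete. The 8-methoxy group cannot be carried on the aryne, because methoxy groups would then flank both ends of the triple bond and the regiocontrol would be lost.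
- Comparison: on structure, the chosen plan delivers the free 5-hydroxyl and the 7-methyl ether directly from the fold. On mechanism, the alternative depends on polar regiocontrol of an aryne where the chosen plan depends on symmetry. On step economy, the alternative is somewhat longer overall once A6 and the three steps after A4 are counted.

Alternative 3: The cuts are the C4a–C5, C5–C6 and C7–C8 bonds of ring A, which would be built on a preformed 2-aryl-4-pyranone from the diazoketone A8 and methoxyethyne A9.
- Forward step: irradiation would trigger a Wolff rearrangement that moves the pyranonyl group to the former diazo carbon (future C8) and gives a ketene conjugated with the pyranone C=C. Cycloaddition with A9, 4π opening of the 3-methoxycyclobutenone and 6π closure onto the future C4a, then tautomerisation, would give A7 (Danheiser benzannulation). A7 has the same structure as 13.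
- In its favour: ketene and ynol-ether polarity fix the hydroxyl at C5 and the methoxy group at C7. On this point it equals the chosen plan, and it is better in arriving at the flavone oxidation level without a dehydrogenation.
- Against it: A8 needs a 6-aryl-4-oxopyran-2-carboxylic acid, its activation and a hazardous diazoalkane reagent, some four or five steps. A9 is volatile and unstable and is not a shelf reagent. 4-Pyranones are themselves photoreactive. The electrocyclisation must engage a C=C that is part of a cross-conjugated vinylogous ester. The end game after A7 is the same as after 13, so nothing is saved there.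
- Comparison: on structure, both plans make the same intermediate with the same regiocontrol. On mechanism, the alternative is a pericyclic cascade of four events where the chosen plan is a single chelation-controlled Claisen condensation. On step economy, it is longer and needs photochemical and diazo handling.

Key step: step 4

Remarks on the chemistry:
- The open-chain ester 10 keeps the ester carbon and the carbon chain cis on the enol-ether double bond, as in the pyrone. Because the methoxy group outranks the chain carbon, the correct descriptor is (2E); a (2Z) label for this species would be wrong.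
- Compounds 1, 4 and 6, LiN(iPr)2 solution and Mg(OMe)2 solution in methanol are taken as purchasable.

## Route

Step 1
Reactants: 1 1,2,3,4-tetramethoxybenzene
Product: 3 2,3,4,5-tetramethoxybenzaldehyde, via N,N-dimethyl(2,3,4,5-tetramethoxyphenyl)methaniminium dichlorophosphate 2 (not isolated)
Conditions: POCl3, DMF, 0 → 80 °C; then H2O, 60 °C
Reagents that add atoms: N,N-dimethylformamide, CN(C)C=O; water, O
Why: Vilsmeier–Haack formylation of a strongly activated arene; the two free positions of 1 are equivalent by symmetry, so only one aldehyde can form, and hydrolysis of iminium salt 2 releases it.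

Step 2
Reactants: 3 2,3,4,5-tetramethoxybenzaldehyde; 4 diethyl {2-[methoxy(methyl)amino]-2-oxoethyl}phosphonate
Product: 5 (2E)-N-methoxy-N-methyl-3-(2,3,4,5-tetramethoxyphenyl)prop-2-enamide
Conditions: NaH, THF, 0 °C → rt
Reagents that add atoms: none
Why: Horner–Wadsworth–Emmons olefination with a stabilised phosphonate anion, which should give the E alkene under thermodynamic control and install the acylating function in the same step.

Step 3
Reactants: 6 4-methoxy-6-methyl-2H-pyran-2-one; 5 (2E)-N-methoxy-N-methyl-3-(2,3,4,5-tetramethoxyphenyl)prop-2-enamide
Product: 9 4-methoxy-6-[(3E)-2-oxo-4-(2,3,4,5-tetramethoxyphenyl)but-3-en-1-yl]-2H-pyran-2-one, via [(4-methoxy-2-oxo-2H-pyran-6-yl)methyl]lithium 7 (not isolated), via lithium (3E)-2-[methoxy(methyl)amino]-1-(4-methoxy-2-oxo-2H-pyran-6-yl)-4-(2,3,4,5-tetramethoxyphenyl)but-3-en-2-olate 8 (not isolated)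
Conditions: 6 (2.0 equiv), LiN(iPr)2 (1.9 equiv), THF, −78 °C; then 5 (1.0 equiv), −78 → −30 °C; 1 M HCl
Reagents that add atoms: none
Why: Vinylogous deprotonation of the 6-methyl group gives the extended enolate 7, which should add 1,2 to the N-methoxy-N-methylamide (Weinreb ketone synthesis); the chelated adduct 8 collapses only on the acidic quench, so neither over-addition nor proton transfer from the product ketone can interfere.

Step 4
Reactants: 9 4-methoxy-6-[(3E)-2-oxo-4-(2,3,4,5-tetramethoxyphenyl)but-3-en-1-yl]-2H-pyran-2-one
Product: 11 (2E)-1-(2,6-dihydroxy-4-methoxyphenyl)-3-(2,3,4,5-tetramethoxyphenyl)prop-2-en-1-one, via methyl (2E,8E)-3-methoxy-5,7-dioxo-9-(2,3,4,5-tetramethoxyphenyl)nona-2,8-dienoate 10 (not isolated)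
Conditions: Mg(OMe)2 (5 equiv), MeOH, reflux, N2; then 1 M HCl, 0 °C
Reagents that add atoms: none
Why: Methoxide from Mg(OMe)2 adds to the lactone carbonyl of 9 and opens the pyrone to the magnesium chelate of the tricarbonyl ester 10, in which ester carbon and chain remain cis on the enol-ether double bond as they were in the ring. The magnesium enolate of the 5,7-diketone then attacks the ester carbonyl through its central carbon, a 6-exo-trig Claisen (Dieckmann-type) acylation that forms the C4a–C5 bond and closes ring A; loss of methoxide and enolisation give the aromatic ketone 11. The closest known reaction type is the biomimetic base-induced recyclisation of 6-(2-oxoalkyl)-4-methoxy-2-pyrones to acylphloroglucinols, the laboratory counterpart of the chalcone synthase fold. No stereocentre is formed. The step needs Claisen rather than aldol folding and C- rather than O-acylation: the enol ether at the former pyrone C4 cannot act as an aldol donor, which closes the resorcylate mode, and chelation by the divalent magnesium ion holds the diketone as a carbon nucleophile next to the activated ester. The enone must also survive: conjugate addition of methoxide is reversible whereas aromatisation is not, so 11 should be the thermodynamic sink. Any 11 that closes further to 12 under the basic conditions is no loss, because step 5 carries both to 13.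

Step 5
Reactants: 11 (2E)-1-(2,6-dihydroxy-4-methoxyphenyl)-3-(2,3,4,5-tetramethoxyphenyl)prop-2-en-1-one
Product: 13 5-hydroxy-7-methoxy-2-(2,3,4,5-tetramethoxyphenyl)-4H-chromen-4-one, via racemic 5-hydroxy-7-methoxy-2-(2,3,4,5-tetramethoxyphenyl)-2,3-dihydro-4H-chromen-4-one 12 (not isolated)
Conditions: I2 (0.1 equiv), DMSO, 130 °C
Reagents that add atoms: none
Why: Iodine-catalysed oxidative cyclisation of a 2'-hydroxychalcone: oxa-Michael closure through either of the two equivalent hydroxyls gives flavanone 12, and α-iodination with loss of HI gives the flavone while DMSO reoxidises iodide. The racemic C2 stereocentre of 12 is erased.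

Step 6
Reactants: 13 5-hydroxy-7-methoxy-2-(2,3,4,5-tetramethoxyphenyl)-4H-chromen-4-one
Product: 15 5,8-dihydroxy-7-methoxy-2-(2,3,4,5-tetramethoxyphenyl)-4H-chromen-4-one, via potassium 5-hydroxy-7-methoxy-4-oxo-2-(2,3,4,5-tetramethoxyphenyl)-4H-chromen-8-yl sulfate 14 (not isolated)
Conditions: K2S2O8, aq. KOH, pyridine, 15–20 °C; then HCl, 90 °C, N2
Reagents that add atoms: potassium peroxodisulfate, [K+].[K+].[O-]S(=O)(=O)OOS(=O)(=O)[O-]
Why: Elbs persulfate oxidation: the 5-phenoxide attacks a peroxide oxygen of peroxodisulfate through its para carbon C8 to give aryl sulfate 14, which dilute acid hydrolyses to the quinol. C8 is the only position para to the phenoxide oxygen, and ring B has no free phenol to compete.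

Step 7
Reactants: 15 5,8-dihydroxy-7-methoxy-2-(2,3,4,5-tetramethoxyphenyl)-4H-chromen-4-one
Product: 16 5-hydroxy-7,8-dimethoxy-2-(2,3,4,5-tetramethoxyphenyl)-4H-chromen-4-one
Conditions: MeI (1.05 equiv), K2CO3, acetone, reflux, N2
Reagents that add atoms: iodomethane, CI
Why: Williamson ether synthesis; the 5-hydroxyl is held in a hydrogen bond to the C4 carbonyl and is much less nucleophilic under weak base, so one equivalent of iodomethane should alkylate the 8-hydroxyl only.

## Compound list

1 | 1,2,3,4-tetramethoxybenzene | COc1ccc(OC)c(OC)c1OC | starting material
2 | N,N-dimethyl(2,3,4,5-tetramethoxyphenyl)methaniminium dichlorophosphate | COc1cc(C=[N+](C)C)c(OC)c(OC)c1OC.[O-]P(Cl)(Cl)=O | intermediate (not isolated)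
3 | 2,3,4,5-tetramethoxybenzaldehyde | COc1cc(C=O)c(OC)c(OC)c1OC | intermediate
4 | diethyl {2-[methoxy(methyl)amino]-2-oxoethyl}phosphonate | CCOP(=O)(CC(=O)N(C)OC)OCC | starting material
5 | (2E)-N-methoxy-N-methyl-3-(2,3,4,5-tetramethoxyphenyl)prop-2-enamide | CON(C)C(=O)/C=C/c1cc(OC)c(OC)c(OC)c1OC | intermediate
6 | 4-methoxy-6-methyl-2H-pyran-2-one | COc1cc(C)oc(=O)c1 | starting material
7 | [(4-methoxy-2-oxo-2H-pyran-6-yl)methyl]lithium | [Li]Cc1cc(OC)cc(=O)o1 | intermediate (not isolated)
8 | lithium (3E)-2-[methoxy(methyl)amino]-1-(4-methoxy-2-oxo-2H-pyran-6-yl)-4-(2,3,4,5-tetramethoxyphenyl)but-3-en-2-olate, racemic | COc1cc(CC([O-])(/C=C/c2cc(OC)c(OC)c(OC)c2OC)N(C)OC)oc(=O)c1.[Li+] | intermediate (not isolated)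
9 | 4-methoxy-6-[(3E)-2-oxo-4-(2,3,4,5-tetramethoxyphenyl)but-3-en-1-yl]-2H-pyran-2-one | COc1cc(CC(=O)/C=C/c2cc(OC)c(OC)c(OC)c2OC)oc(=O)c1 | intermediate
10 | methyl (2E,8E)-3-methoxy-5,7-dioxo-9-(2,3,4,5-tetramethoxyphenyl)nona-2,8-dienoate (present as its magnesium chelate) | COC(=O)/C=C(\CC(=O)CC(=O)/C=C/c1cc(OC)c(OC)c(OC)c1OC)OC | intermediate (not isolated)
11 | (2E)-1-(2,6-dihydroxy-4-methoxyphenyl)-3-(2,3,4,5-tetramethoxyphenyl)prop-2-en-1-one | COc1cc(O)c(C(=O)/C=C/c2cc(OC)c(OC)c(OC)c2OC)c(O)c1 | intermediate
12 | 5-hydroxy-7-methoxy-2-(2,3,4,5-tetramethoxyphenyl)-2,3-dihydro-4H-chromen-4-one, racemic | COc1cc(O)c2c(c1)OC(c1cc(OC)c(OC)c(OC)c1OC)CC2=O | intermediate (not isolated)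
13 | 5-hydroxy-7-methoxy-2-(2,3,4,5-tetramethoxyphenyl)-4H-chromen-4-one | COc1cc(O)c2c(=O)cc(-c3cc(OC)c(OC)c(OC)c3OC)oc2c1 | intermediate
14 | potassium 5-hydroxy-7-methoxy-4-oxo-2-(2,3,4,5-tetramethoxyphenyl)-4H-chromen-8-yl sulfate | COc1cc(O)c2c(=O)cc(-c3cc(OC)c(OC)c(OC)c3OC)oc2c1OS(=O)(=O)[O-].[K+] | intermediate (not isolated)
15 | 5,8-dihydroxy-7-methoxy-2-(2,3,4,5-tetramethoxyphenyl)-4H-chromen-4-one | COc1cc(O)c2c(=O)cc(-c3cc(OC)c(OC)c(OC)c3OC)oc2c1O | intermediate
16 | 5-hydroxy-7,8-dimethoxy-2-(2,3,4,5-tetramethoxyphenyl)-4H-chromen-4-one | COc1cc(-c2cc(=O)c3c(O)cc(OC)c(OC)c3o2)c(OC)c(OC)c1OC | target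

## Step count and least certain steps

Total: 7 steps. Longest linear sequence: 7 steps, from 1 to 16; 4 and 6 enter as purchased materials.

Step 4 (key step). The opened tricarbonyl chain may fragment by methoxide attack on a ketone (retro-Claisen), or the diketone may add to the enone as a carbon or oxygen nucleophile, before the Claisen closure occurs. The cinnamoyl unit is a second electrophile, and the chain is base-labile until it aromatises. Fallback: ring A is bought instead of built. Commercial 1-(2,6-dihydroxy-4-methoxyphenyl)ethan-1-one F1 would be protected with chloromethyl methyl ether and iPr2NEt as 1-[4-methoxy-2,6-bis(methoxymethoxy)phenyl]ethan-1-one F2. Claisen–Schmidt condensation of F2 with 3 (KOH, EtOH) would give (2E)-1-[4-methoxy-2,6-bis(methoxymethoxy)phenyl]-3-(2,3,4,5-tetramethoxyphenyl)prop-2-en-1-one F3. HCl in methanol would remove both acetals, and the route is rejoined at 11.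

Step 6. Conversion may stay low and over-oxidation may occur, because peroxodisulfate reacts slowly with a chelated, electron-poor phenoxide while the quinol product is more easily oxidised than the starting phenol; prolonged alkali may also open ring C. Unreacted 13 can be recovered before the hydrolysis, and a reducing work-up protects the quinol. Fallback, setting out from 13:
- exhaustive methylation (excess MeI, K2CO3, DMF, 60 °C) would give 5,7-dimethoxy-2-(2,3,4,5-tetramethoxyphenyl)-4H-chromen-4-one F4;
- N-bromosuccinimide should brominate the most activated position, C8, to give 8-bromo-5,7-dimethoxy-2-(2,3,4,5-tetramethoxyphenyl)-4H-chromen-4-one F5;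
- NaOMe with CuBr in DMF–MeOH at 110 °C would give 5,7,8-trimethoxy-2-(2,3,4,5-tetramethoxyphenyl)-4H-chromen-4-one F6;
- BCl3 in CH2Cl2 at −78 → 0 °C would cleave only the methyl ether peri to the carbonyl, so the route is rejoined at 16 and step 7 is bypassed.

Step 3. Deprotonation may occur on the pyrone ring at C3 and not at the methyl group, or the extended enolate may add in conjugate fashion to the unsaturated amide; a delocalised, stabilised anion is a soft nucleophile and the amide is a sluggish acyl acceptor. Fallback, setting out from 5: reduction with iBu2AlH at −78 °C would give (2E)-3-(2,3,4,5-tetramethoxyphenyl)prop-2-enal F7. Anion 7 (from 6) should add 1,2 to this aldehyde to give racemic 6-[(3E)-2-hydroxy-4-(2,3,4,5-tetramethoxyphenyl)but-3-en-1-yl]-4-methoxy-2H-pyran-2-one F8. Oxidation of the allylic alcohol with MnO2 rejoins the route at 9.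

Step 5. Electrophilic iodination of the electron-rich ring A, or ether cleavage by the HI formed at 130 °C, may accompany the dehydrogenation. Fallback, setting out from 11: closure to flavanone 12 under mild conditions (NaOAc, EtOH, reflux) with isolation, then dehydrogenation with 2,3-dichloro-5,6-dicyano-1,4-benzoquinone in dioxane at reflux, which rejoins the route at 13 without any halogen present.

Step 7. Methylation of both phenols or air oxidation of the quinol to the quinone under base would erode the selectivity, since the hydroquinone anion is a strong reductant and the 5-hydroxyl is deactivated but not inert. Fallback, setting out from 15: exhaustive methylation (excess MeI, K2CO3, DMF, 60 °C) would give 5,7,8-trimethoxy-2-(2,3,4,5-tetramethoxyphenyl)-4H-chromen-4-one F9, identical in structure with F6. Selective cleavage of the 5-methyl ether with BCl3 in CH2Cl2 then rejoins the route at 16.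

## Further compounds

F1 | step 4 | 1-(2,6-dihydroxy-4-methoxyphenyl)ethan-1-one | COc1cc(O)c(C(C)=O)c(O)c1
F2 | step 4 | 1-[4-methoxy-2,6-bis(methoxymethoxy)phenyl]ethan-1-one | COCOc1cc(OC)cc(OCOC)c1C(C)=O
F3 | step 4 | (2E)-1-[4-methoxy-2,6-bis(methoxymethoxy)phenyl]-3-(2,3,4,5-tetramethoxyphenyl)prop-2-en-1-one | COCOc1cc(OC)cc(OCOC)c1C(=O)/C=C/c1cc(OC)c(OC)c(OC)c1OC
F4 | step 6 | 5,7-dimethoxy-2-(2,3,4,5-tetramethoxyphenyl)-4H-chromen-4-one | COc1cc(OC)c2c(=O)cc(-c3cc(OC)c(OC)c(OC)c3OC)oc2c1
F5 | step 6 | 8-bromo-5,7-dimethoxy-2-(2,3,4,5-tetramethoxyphenyl)-4H-chromen-4-one | COc1cc(OC)c2c(=O)cc(-c3cc(OC)c(OC)c(OC)c3OC)oc2c1Br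
F6 | step 6 | 5,7,8-trimethoxy-2-(2,3,4,5-tetramethoxyphenyl)-4H-chromen-4-one | COc1cc(OC)c2c(=O)cc(-c3cc(OC)c(OC)c(OC)c3OC)oc2c1OC
F7 | step 3 | (2E)-3-(2,3,4,5-tetramethoxyphenyl)prop-2-enal | COc1cc(/C=C/C=O)c(OC)c(OC)c1OC
F8 | step 3 | 6-[(3E)-2-hydroxy-4-(2,3,4,5-tetramethoxyphenyl)but-3-en-1-yl]-4-methoxy-2H-pyran-2-one, racemic | COc1cc(CC(O)/C=C/c2cc(OC)c(OC)c(OC)c2OC)oc(=O)c1
F0 | step 5 | none | none
F9 | step 7 | 5,7,8-trimethoxy-2-(2,3,4,5-tetramethoxyphenyl)-4H-chromen-4-one (identical with F6) | COc1cc(OC)c2c(=O)cc(-c3cc(OC)c(OC)c(OC)c3OC)oc2c1OC
A1 | alternative 1 | 2-(2,5-dihydroxy-3,4-dimethoxyphenyl)-5,7,8-trimethoxy-4H-chromen-4-one | COc1cc(OC)c2c(=O)cc(-c3cc(O)c(OC)c(OC)c3O)oc2c1OC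
A2 | alternative 1 | 4-hydroxy-2,3-dimethoxy-4-[(E)-2-(5,7,8-trimethoxy-4-oxo-4H-chromen-2-yl)ethenyl]cyclobut-2-en-1-one, racemic | COC1=C(OC)C(O)(/C=C/c2cc(=O)c3c(OC)cc(OC)c(OC)c3o2)C1=O
A3 | alternative 1 | 3,4-dimethoxycyclobut-3-ene-1,2-dione (dimethyl squarate) | COC1=C(OC)C(=O)C1=O
A4 | alternative 2 | 5,7-dimethoxy-2-(2,3,4,5-tetramethoxyphenyl)-4H-chromen-4-one (identical with F4) | COc1cc(OC)c2c(=O)cc(-c3cc(OC)c(OC)c(OC)c3OC)oc2c1
A5 | alternative 2 | 3-(2,3,4,5-tetramethoxyphenyl)prop-2-ynoic acid | COc1cc(C#CC(O)=O)c(OC)c(OC)c1OC
A6 | alternative 2 | 3,5-dimethoxy-2-(trimethylsilyl)phenyl trifluoromethanesulfonate | COc1cc(OC)c([Si](C)(C)C)c(OS(=O)(=O)C(F)(F)F)c1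
A7 | alternative 3 | 5-hydroxy-7-methoxy-2-(2,3,4,5-tetramethoxyphenyl)-4H-chromen-4-one (identical with 13) | COc1cc(O)c2c(=O)cc(-c3cc(OC)c(OC)c(OC)c3OC)oc2c1
A8 | alternative 3 | 2-diazo-1-[4-oxo-6-(2,3,4,5-tetramethoxyphenyl)-4H-pyran-2-yl]ethan-1-one | COc1cc(-c2cc(=O)cc(C(=O)C=[N+]=[N-])o2)c(OC)c(OC)c1OC
A9 | alternative 3 | methoxyethyne | COC#C
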